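Each of the four constants multiplies a reagent concentration, and I started there.

    substrate + reagent → mono adduct + by-product (k1 = 685 /M/s)
    reagent + mono adduct → bis adduct + by-product (k2 = 592 /M/s)
    reagent + mono adduct → over-reaction product (k3 = 19.9 /M/s)
    reagent + bis adduct → triple product + by-product (k4 = 394 /M/s)

all flasks: time 80 s
- theta: substrate 0.50 mM (fed, over 15 s); reagent 0.900 mM; all else is in the flask from the start; the feed brings no volume worth counting
- alpha: substrate 0.50 mM (in portions, 3, over 15 s); reagent 0.900 mM; first portion at the start, last at 15 s
- gamma: substrate 0.50 mM; reagent 0.900 mM; everything together at the start
- zeta: substrate 0.50 mM; reagent 0.900 mM (fed, over 15 s); all else is in the flask from the start; the feed brings no volume worth counting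

* the best flask by share of mono adduct in mono adduct plus bis adduct; "all alike" if 1.5 percentage points covers them all (theta / alpha / gamma / zeta / all alike)
* share of mono adduct in mono adduct plus bis adduct at the end, theta
* share of mono adduct in mono adduct plus bis adduct at the end, alpha
* share of mono adduct in mono adduct plus bis adduct at the end, gamma
* share of mono adduct in mono adduct plus bis adduct at the end, zeta

Reagent stands as a first-order factor on every arrow, so it cancels from the ratio of any two rates. With the substrate in from the start, the proportions among the adducts therefore follow how far the run has gone, not how quickly it got there. So I expected zeta, where the reagent is fed, to land on the share of gamma, provided the same reagent is used up in both.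

But how far can a run go? With the charges of gamma, mono adduct has a half-life of 1.3 s by step 2 and bis adduct one of 2.0 s by step 4, both short against 80 s, so I looked to the amounts and not to the time. A substrate carried through to triple product takes three reagent, so the charge asks for 1.50 mM. Reagent charged over that demand comes to 0.600; this ratio, reagent charged over three times substrate charged, is my reagent cover. The four flasks share these charges, and with the cover below one, reagent is the limiting reagent, so I expected a mixture at the end. I could not reckon the substrate feeds by hand, so I set no share.

The forecast named alpha best, with 47.5% for theta, 50.5% for alpha, 42.6% for gamma and 42.6% for zeta, holding that feeding reagent “only stretches the clock”.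

I then read 47.8% for theta, 50.1% for alpha, 42.7% for gamma and 42.7% for zeta, so alpha stood highest. In gamma, at cover 0.600, reagent stood at 0% of its charge after 80.0 s, with triple product at 26.4% of the substrate. A neighbour of gamma charged with 0.20 mM of substrate has a cover of 1.50, above one, and subtracting its demand leaves 33.3% of the reagent. That neighbour read 34.1% of reagent left, triple product at 96.7% of the substrate, and a share of mono adduct of 0.287%.

All constants are those of an exercise; the rest is arithmetic.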